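Remark on the chemistry: the chain carbons are called Cα (the ketone carbon, bonded to ring B, the 4-hydroxy-3,5-dimethoxyphenyl ring), Cβ (the stereocentre, bonded through oxygen to ring A, the vanillic acid ring) and Cγ (the CH2OH carbon). Benzyl bromoacetate 3 is assumed to be commercial, like 1, 6 and 9.

## Analysis of the target

The target is an open-chain 8-O-4' neolignan at the α-ketone level, with no ring to close. Its chain Cα(=O)–Cβ(H)(OAr)–CγH2OH has Cα bonded to C1 of ring B, and the oxygen on Cβ bonded to C4 of ring A (3-methoxybenzoic acid). There is one stereocentre, Cβ, which the SMILES defines as S (priorities OAr > C=O > CH2OH > H). That centre is the main difficulty: its hydrogen is α to an aryl ketone and geminal to an aryloxy group, so it is lost by enolisation in base and, more slowly, in acid. The β-hydroxy ketone can also lose water to the aryloxy enone or lose Cγ by retro-aldol cleavage, and the free phenol para to the ketone and the free carboxylic acid limit the reagents that can be used at the end. Making the Cβ–O ether by displacement at Cβ would need an electrophile that is enolisable and prone to elimination. The strategy rests on reading Cα–Cβ as an aldol bond: with Cα as a carbinol and Cγ as a carboxyl carbon, the chain is the adduct of an enolate of a ring A aryloxyacetic acid and a ring B benzaldehyde.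

## Retrosynthetic reasoning

Target 16 is traced back to ketone 15, in which the acid of ring A is a tert-butyl ester and the phenol of ring B is a methoxymethyl ether. No skeletal bond is cut. Both groups fall in one acidic operation, and both withstand the base, Lewis acid, hydride and quinone oxidant used earlier. The forward step has to release them without enolising Cβ.

Ketone 15 is traced back to diol 14 by changing Cα=O into Cα–OH. As a carbinol, Cα no longer acidifies the hydrogen on Cβ, and the chain becomes an aldol retron. The forward step must oxidise the secondary benzylic alcohol next to a free primary one without base. A quinone hydride acceptor can do this because only the Cα–H bond is activated by the electron-rich ring B, whose phenol must therefore stay protected.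

Diol 14 is traced back to aldol adduct 13 by raising Cγ to the acyl carbon of an N-acyl oxazolidinone. The forward step is a hydride cleavage that releases auxiliary 6 and must leave the hindered aryl ester alone.

Adduct 13 is cut at Cα–Cβ into imide 8 and aldehyde 10. This is the only C–C bond of the chain whose cleavage gives two fragments of similar size, each derived from a cheap C6–C1 phenol. Cutting Cβ–O instead would require substitution by a hindered phenol at a carbon α to a carbonyl. Cutting Cα–C1 of ring B would require adding an aryl metal to an acyl unit whose α-centre is already set and labile. The aldol cut gains the chain bond and the Cβ configuration in one step under auxiliary control, through boron enolate 11 and aldolate 12. The carbinol configuration at Cα is irrelevant because it is oxidised later.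

Imide 8 is cut at the N–acyl bond into acid 5 and auxiliary 6, joined in the forward direction through mixed anhydride 7.

Acid 5 comes from diester 4, which is cut at the aryl O–CH2 bond into phenol 2 and bromoacetate 3. The ether is made while its carbon is an unsubstituted CH2, so it is a simple SN2 reaction with no stereochemical issue. The benzyl ester of 3 is chosen because hydrogenolysis removes it without touching the tert-butyl ester. Phenol 2 is the tert-butyl ester of vanillic acid 1.

Aldehyde 10 is the methoxymethyl ether of syringaldehyde 9.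

## Alternatives that were turned down

Alternative 1: carbene, phenol and a C1 electrophile joined at Cβ.
- Disconnection: the Cβ–O and Cβ–Cγ bonds are cut together. The pieces are the diazoketone 1-[4-(benzyloxy)-3,5-dimethoxyphenyl]-2-diazoethan-1-one A1, benzyl vanillate A2 and formaldehyde A3.
- Forward key step: Rh2(OAc)4 (divalent rhodium) would turn A1 into its rhodium carbene, and the phenol oxygen of A2 would add to the carbene carbon. The oxonium ylide or its enol would then be trapped at carbon by A3 held by a chiral BINOL-derived phosphoric acid, giving the protected ketone A4.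
- For: one step builds both bonds and the stereocentre at the final oxidation level, with a catalyst instead of an auxiliary and no redox detour. On step economy it is clearly stronger than the chosen route.
- Against: a phenol-derived ylide undergoes a very fast 1,2-proton shift, which amounts to plain O–H insertion and delivers neither Cγ nor a stereocentre, and trapping by A3 must outrun it. Enantioselective trapping is known mainly for aryl diazoacetates, which give quaternary centres. Here the acceptor-only diazoketone A1 gives a shorter-lived ylide, and A3 is the smallest possible electrophile for the chiral acid to orient. The product A4 keeps an acidic Cβ–H in contact with the Brønsted acid, so the configuration could erode in the flask. The benzyl groups of A4 must later be hydrogenolysed next to an α-aryloxy ketone.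
- Comparison: the chosen route is several steps longer. In return its stereocontrol comes from a well-understood closed transition state, and Cβ is formed while the neighbouring carbon is a carbinol.

Alternative 2: lipase desymmetrisation.
- Disconnection: none in the skeleton. The stereocentre is traced to the prochiral diol tert-butyl 4-[(1,3-dihydroxypropan-2-yl)oxy]-3-methoxybenzoate A5.
- Forward key step: a lipase transfers the acetyl group of vinyl acetate A6 to one of the two enantiotopic CH2OH arms of A5 and gives the monoacetate A7.
- For: the reaction is catalytic, cheap and scalable, and desymmetrisation of 2-substituted propane-1,3-diols is a mature reaction class. It is also stronger than the chosen route in that either enantiomer of the target could be reached from A7 by choosing which arm to elaborate.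
- Against: no C–C bond is formed. The free arm of A7 would still have to be oxidised, arylated with a metalated ring B unit and oxidised again. This passes through an α-aryloxy carbonyl stage that is configurationally labile and carries a β-acetoxy leaving group. The acetate must finally be removed from a β-acyloxy ketone, where elimination and base-induced racemisation compete. Acyl migration between the two arms of A7 would also erode its enantiomeric purity.
- Comparison: the chosen route needs a stoichiometric auxiliary, but it forms the chain bond and the stereocentre in the same step and reaches the target in fewer operations after the stereocentre is set.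

Alternative 3: base-free acyl–aryl coupling.
- Disconnection: the Cα–C1(ring B) bond. The pieces are the S-phenyl thioester A8 and [3,5-dimethoxy-4-(methoxymethoxy)phenyl]boronic acid A9.
- Forward key step: a Liebeskind–Srogl coupling with Pd2(dba)3 (zerovalent palladium), tri(2-furyl)phosphine and copper thiophene-2-carboxylate, CuTC (monovalent copper), would join A8 and A9 to give the silyl-protected ketone A10.
- For: the coupling is neutral and has an analogy in racemisation-free ketone synthesis from α-amino thioesters. It gives the ketone A10 directly, with no sacrificial carbinol centre and no late oxidation, and on these points it is as strong as or stronger than the chosen route.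
- Against: the stereochemical problem is only moved into A8, which must itself be made enantiopure. That would probably mean an invertive etherification of a glycerate-type α-hydroxy ester, where β-elimination threatens, followed by ester-to-thioester exchange at a centre more acidic than in the α-amino cases. Cβ would then sit α to an activated acyl group or a ketone through four or more steps, including a silyl ether removal.
- Comparison: the chosen route pays with an auxiliary and a redox detour. In return Cβ is enolisable only in its last two steps.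

Key step: step 6

## Route

Step 1
Reactants: 1 vanillic acid (4-hydroxy-3-methoxybenzoic acid)
Product: 2 tert-butyl 4-hydroxy-3-methoxybenzoate
Conditions: Me2NCH(OtBu)2, toluene, 80 °C
Reagents that add atoms: N,N-dimethylformamide di-tert-butyl acetal, CN(C)C(OC(C)(C)C)OC(C)(C)C
Why: Esterification with an amide acetal: the carboxylic acid protonates the acetal and the carboxylate takes up the tert-butyl group, while the much less acidic phenol stays free, as is usual for hydroxybenzoic acids.

Step 2
Reactants: 2 tert-butyl 4-hydroxy-3-methoxybenzoate; 3 benzyl bromoacetate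
Product: 4 tert-butyl 4-[2-(benzyloxy)-2-oxoethoxy]-3-methoxybenzoate
Conditions: K2CO3, acetone, reflux
Reagents that add atoms: none
Why: Williamson ether synthesis: the phenoxide displaces bromide from the activated primary α-bromo ester, and no stereocentre is involved; the tert-butyl ester is inert to carbonate.

Step 3
Reactants: 4 tert-butyl 4-[2-(benzyloxy)-2-oxoethoxy]-3-methoxybenzoate
Product: 5 [4-(tert-butoxycarbonyl)-2-methoxyphenoxy]acetic acid
Conditions: H2 (1 atm), 10% Pd/C, EtOAc, rt
Reagents that add atoms: none
Why: Hydrogenolysis of the benzyl ester; the tert-butyl ester and the non-benzylic aryl O–CH2 ether are not cleaved under these conditions.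

Step 4
Reactants: 5 [4-(tert-butoxycarbonyl)-2-methoxyphenoxy]acetic acid; 6 (R)-4-benzyl-1,3-oxazolidin-2-one
Product: 8 tert-butyl 4-{2-[(4R)-4-benzyl-2-oxo-1,3-oxazolidin-3-yl]-2-oxoethoxy}-3-methoxybenzoate, via pivalic mixed anhydride 7 (not isolated)
Conditions: PivCl, Et3N, THF, −20 °C; then LiCl, 6, −20 °C → rt
Reagents that add atoms: pivaloyl chloride, CC(C)(C)C(=O)Cl (its atoms reach only intermediate 7 and leave again as pivalic acid)
Why: N-Acylation of an oxazolidinone through a mixed pivalic anhydride with LiCl and Et3N; the auxiliary attacks the unhindered aryloxyacetyl carbonyl of 7 and not the pivaloyl carbonyl, and the stereocentre of 6 is untouched.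

Step 5
Reactants: 9 syringaldehyde (4-hydroxy-3,5-dimethoxybenzaldehyde)
Product: 10 3,5-dimethoxy-4-(methoxymethoxy)benzaldehyde
Conditions: MOMCl, iPr2NEt, CH2Cl2, 0 °C → rt
Reagents that add atoms: chloromethyl methyl ether, COCCl
Why: O-Alkylation of the acidic para-formyl phenol as its methoxymethyl ether, which blocks quinone methide formation and phenol oxidation in steps 6 and 8.

Step 6
Reactants: 8 tert-butyl 4-{2-[(4R)-4-benzyl-2-oxo-1,3-oxazolidin-3-yl]-2-oxoethoxy}-3-methoxybenzoate; 10 3,5-dimethoxy-4-(methoxymethoxy)benzaldehyde
Product: 13 tert-butyl 4-{[(2R,3S)-1-[(4R)-4-benzyl-2-oxo-1,3-oxazolidin-3-yl]-3-[3,5-dimethoxy-4-(methoxymethoxy)phenyl]-3-hydroxy-1-oxopropan-2-yl]oxy}-3-methoxybenzoate, via Z dibutylboron enolate 11 (not isolated), via dibutylboron aldolate 12 (not isolated)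
Conditions: Bu2BOTf, iPr2NEt, CH2Cl2, −78 → 0 °C; 10, −78 → 0 °C; then pH 7 phosphate buffer, MeOH, 30% H2O2, 0 °C
Reagents that add atoms: dibutylboron triflate, CCCCB(CCCC)OS(=O)(=O)C(F)(F)F (boron and butyl groups are carried only by intermediates 11 and 12)
Why: Bu2BOTf binds the imide carbonyl and iPr2NEt removes one of the two equivalent OCH2 protons, giving the Z(O) boron enolate 11 with the aryloxy group cis to the O–B bond, as is general for soft enolisation of N-acyl oxazolidinones. Boron carries two butyl groups and can bind only the enolate oxygen and the aldehyde oxygen, so the oxazolidinone carbonyl is free and turns away from the enolate C–O bond to oppose the dipoles. The Cα–Cβ bond then forms in a closed chair (Zimmerman–Traxler) transition state with the aryl group of 10 equatorial, which turns Z geometry into the syn relation of Cβ and Cα. In this arrangement the (R)-benzyl group covers one enolate face and 10 adds to the other, which sets Cβ as 2R by auxiliary control and, through the chair, Cα as 3S. The closest known reaction type is the Evans syn aldol of alkoxyacetyl and aryloxyacetyl (glycolate) oxazolidinones with aromatic aldehydes; no ring is closed. The step needs enolate geometry and face selectivity, which the auxiliary and the short B–O bonds secure, and it needs unambiguous enolisation, which is secured because 8 has a single acidic CH2 and 10 cannot enolise. Buffered H2O2 cleaves the B–O bond of aldolate 12 without a base strong enough to cause retro-aldol cleavage or epimerisation.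

Step 7
Reactants: 13 tert-butyl 4-{[(2R,3S)-1-[(4R)-4-benzyl-2-oxo-1,3-oxazolidin-3-yl]-3-[3,5-dimethoxy-4-(methoxymethoxy)phenyl]-3-hydroxy-1-oxopropan-2-yl]oxy}-3-methoxybenzoate
Product: 14 tert-butyl 4-{[(1S,2S)-1-[3,5-dimethoxy-4-(methoxymethoxy)phenyl]-1,3-dihydroxypropan-2-yl]oxy}-3-methoxybenzoate
Conditions: LiBH4, MeOH (1 equiv), THF, 0 °C
Reagents that add atoms: none
Why: Reductive cleavage of the N-acyl oxazolidinone: hydride attacks the activated exocyclic carbonyl, auxiliary 6 is released and the acyl carbon ends as CγH2OH, while the hindered, electron-rich tert-butyl benzoate is not reduced at 0 °C. Cβ is not deprotonated, so its geometry is kept; its descriptor changes from R to S only because the priorities change.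

Step 8
Reactants: 14 tert-butyl 4-{[(1S,2S)-1-[3,5-dimethoxy-4-(methoxymethoxy)phenyl]-1,3-dihydroxypropan-2-yl]oxy}-3-methoxybenzoate
Product: 15 tert-butyl 4-{[(2S)-1-[3,5-dimethoxy-4-(methoxymethoxy)phenyl]-3-hydroxy-1-oxopropan-2-yl]oxy}-3-methoxybenzoate
Conditions: DDQ (1.3 equiv), 1,4-dioxane, 25 → 50 °C
Reagents that add atoms: none
Why: Benzylic oxidation by hydride abstraction: DDQ removes the Cα–H activated by the alkoxy-substituted ring B and the oxocarbenium ion collapses to the aryl ketone, while the primary aliphatic alcohol has no such activation, as is known for etherified β-O-4 lignin model diols. The medium is neutral to weakly acidic, so the newly enolisable Cβ should keep its configuration.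

Step 9
Reactants: 15 tert-butyl 4-{[(2S)-1-[3,5-dimethoxy-4-(methoxymethoxy)phenyl]-3-hydroxy-1-oxopropan-2-yl]oxy}-3-methoxybenzoate
Product: 16 4-{[(2S)-3-hydroxy-1-(4-hydroxy-3,5-dimethoxyphenyl)-1-oxopropan-2-yl]oxy}-3-methoxybenzoic acid
Conditions: CF3CO2H/CH2Cl2/H2O, 0 °C → rt; evaporation with toluene, no basic wash
Reagents that add atoms: none
Why: Acidolysis of the tert-butyl ester (loss of the tert-butyl cation as 2-methylpropene) and hydrolysis of the aryl methoxymethyl acetal in one operation; the ketone deactivates ring B and removes the ionisable benzylic carbinol, and water suppresses trifluoroacetylation of the CγH2OH group. Short contact at low temperature and a base-free work-up are meant to keep Cβ from enolising.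

## Compound list

1 | vanillic acid (4-hydroxy-3-methoxybenzoic acid) | COc1cc(C(=O)O)ccc1O | starting material
2 | tert-butyl 4-hydroxy-3-methoxybenzoate | COc1cc(C(=O)OC(C)(C)C)ccc1O | intermediate
3 | benzyl bromoacetate | BrCC(=O)OCc1ccccc1 | starting material
4 | tert-butyl 4-[2-(benzyloxy)-2-oxoethoxy]-3-methoxybenzoate | COc1cc(C(=O)OC(C)(C)C)ccc1OCC(=O)OCc1ccccc1 | intermediate
5 | [4-(tert-butoxycarbonyl)-2-methoxyphenoxy]acetic acid | COc1cc(C(=O)OC(C)(C)C)ccc1OCC(=O)O | intermediate
6 | (R)-4-benzyl-1,3-oxazolidin-2-one | O=C1N[C@H](Cc2ccccc2)CO1 | starting material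
7 | [4-(tert-butoxycarbonyl)-2-methoxyphenoxy]acetic pivalic anhydride (mixed anhydride, not isolated) | COc1cc(C(=O)OC(C)(C)C)ccc1OCC(=O)OC(=O)C(C)(C)C | intermediate
8 | tert-butyl 4-{2-[(4R)-4-benzyl-2-oxo-1,3-oxazolidin-3-yl]-2-oxoethoxy}-3-methoxybenzoate | COc1cc(C(=O)OC(C)(C)C)ccc1OCC(=O)N1[C@H](Cc2ccccc2)COC1=O | intermediate
9 | syringaldehyde (4-hydroxy-3,5-dimethoxybenzaldehyde) | COc1cc(C=O)cc(OC)c1O | starting material
10 | 3,5-dimethoxy-4-(methoxymethoxy)benzaldehyde | COCOc1c(OC)cc(C=O)cc1OC | intermediate
11 | Z dibutylboron enolate of imide 8 (not isolated) | CCCCB(CCCC)O/C(=C\Oc1ccc(C(=O)OC(C)(C)C)cc1OC)N1[C@H](Cc2ccccc2)COC1=O | intermediate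
12 | O-dibutylboryl derivative (boron aldolate) of adduct 13 (not isolated) | COc1cc(C(=O)OC(C)(C)C)ccc1O[C@@H](C(=O)N1[C@H](Cc2ccccc2)COC1=O)[C@@H](OB(CCCC)CCCC)c1cc(OC)c(OCOC)c(OC)c1 | intermediate
13 | tert-butyl 4-{[(2R,3S)-1-[(4R)-4-benzyl-2-oxo-1,3-oxazolidin-3-yl]-3-[3,5-dimethoxy-4-(methoxymethoxy)phenyl]-3-hydroxy-1-oxopropan-2-yl]oxy}-3-methoxybenzoate | COc1cc(C(=O)OC(C)(C)C)ccc1O[C@@H](C(=O)N1[C@H](Cc2ccccc2)COC1=O)[C@@H](O)c1cc(OC)c(OCOC)c(OC)c1 | intermediate
14 | tert-butyl 4-{[(1S,2S)-1-[3,5-dimethoxy-4-(methoxymethoxy)phenyl]-1,3-dihydroxypropan-2-yl]oxy}-3-methoxybenzoate | COc1cc(C(=O)OC(C)(C)C)ccc1O[C@@H](CO)[C@@H](O)c1cc(OC)c(OCOC)c(OC)c1 | intermediate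
15 | tert-butyl 4-{[(2S)-1-[3,5-dimethoxy-4-(methoxymethoxy)phenyl]-3-hydroxy-1-oxopropan-2-yl]oxy}-3-methoxybenzoate | COc1cc(C(=O)OC(C)(C)C)ccc1O[C@@H](CO)C(=O)c1cc(OC)c(OCOC)c(OC)c1 | intermediate
16 | 4-{[(2S)-3-hydroxy-1-(4-hydroxy-3,5-dimethoxyphenyl)-1-oxopropan-2-yl]oxy}-3-methoxybenzoic acid | COc1cc(C(=O)O)ccc1O[C@@H](CO)C(=O)c1cc(OC)c(O)c(OC)c1 | target

## Step count and least certain steps

Total step count: 9. Longest linear sequence: 8 steps (steps 1 to 4 and 6 to 9, from vanillic acid 1); step 5 is the one-step side branch.

Step 6 (key step).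
What may go wrong: enolisation or addition may stall because the boron triflate is held by the many Lewis basic oxygens of 8 and 10. The methoxymethyl acetal may be partly lost on contact with the Lewis acid. Retro-aldol cleavage during work-up may lower the diastereomeric purity.
Fallback: the auxiliary is given up and Cβ is set by dynamic kinetic resolution; the fallback sets out from ester 4 and aldehyde 10 and comes back to the route at diol 14. LiN(iPr)2 in THF at −78 °C converts 4 into its lithium ester enolate F1, and F1 adds to 10 to give, after an aqueous NH4Cl quench, the racemic benzyl β-hydroxy ester F2 as a mixture of diastereomers. Dess–Martin periodinane oxidises F2 to the racemic β-keto ester F3, and the Cβ–H of F3 is acidic enough to racemise continuously. Noyori–Ikariya transfer hydrogenation of F3 with RuCl[(R,R)-TsDPEN](p-cymene) (divalent ruthenium) and HCO2H/Et3N, a reaction type known for α-alkoxy β-keto esters, should reduce one enantiomer selectively to the syn (2R,3S) benzyl hydroxy ester F4. If the sense or the syn/anti preference turns out otherwise, the other catalyst enantiomer is used, since only Cβ has to be right. LiBH4 in THF at 0 °C reduces the α-aryloxy benzyl ester of F4 and spares the tert-butyl ester, which gives 14.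

Step 9.
What may go wrong: acid-promoted enolisation may erode the configuration at Cβ. The β-hydroxy ketone may lose water, the CγH2OH group may be trifluoroacetylated, and the rings may be alkylated by the released tert-butyl cation.
Fallback: the acid-labile groups are replaced by benzyl groups that are removed under neutral conditions; the fallback sets out from imide 8 and syringaldehyde 9 and comes back to the route at target 16. CF3CO2H in CH2Cl2 removes the tert-butyl group of 8 while Cβ is still a CH2 group and gives the carboxylic acid imide F5, and BnBr with KHCO3 in DMF converts F5 into the benzyl ester imide F6. Aldehyde 9 is benzylated with BnBr and K2CO3 in DMF to 4-(benzyloxy)-3,5-dimethoxybenzaldehyde F7. The chemistry of steps 6 to 8 is then repeated in this series: Bu2BOTf and iPr2NEt turn F6 into the Z boron enolate F8, F8 adds to F7 to give the boron aldolate F9, and buffered H2O2 releases from F9 the benzyl-protected aldol adduct F10. NaBH4 in THF/H2O, used in place of LiBH4 to spare the benzyl ester, cleaves the auxiliary of F10 and gives the benzyl-protected diol F11, and DDQ oxidises F11 to the benzyl-protected ketone F12, which is the same compound as A4. H2 over 10% Pd/C in EtOAc at room temperature, stopped once both benzyl groups of F12 are gone, gives 16.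

Step 8.
What may go wrong: hydride abstraction may be slow, because the para oxygen of ring B is twisted out of conjugation by its two methoxy neighbours. Forcing the reaction may then cause over-oxidation or attack on the acetal.
Fallback: the chemoselective oxidation is replaced by protection followed by a non-selective oxidation; the fallback sets out from diol 14 and comes back to the route at target 16. TBSCl and imidazole in CH2Cl2 at 0 °C silylate the primary CγH2OH group of 14 selectively and give the primary silyl ether F13. Dess–Martin periodinane buffered with NaHCO3 oxidises the only free hydroxyl of F13 and gives the silyl-protected ketone F14, which is the same compound as A10. The aqueous CF3CO2H of step 9 removes the silyl, methoxymethyl and tert-butyl groups of F14 together and gives 16.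

## Further compounds

F1 | step 6 | lithium 1-(benzyloxy)-2-[4-(tert-butoxycarbonyl)-2-methoxyphenoxy]ethen-1-olate (lithium enolate of 4, double-bond geometry not defined) | [Li+].[O-]C(OCc1ccccc1)=COc1ccc(C(=O)OC(C)(C)C)cc1OC
F2 | step 6 | benzyl 2-[4-(tert-butoxycarbonyl)-2-methoxyphenoxy]-3-[3,5-dimethoxy-4-(methoxymethoxy)phenyl]-3-hydroxypropanoate (racemic, both diastereomers) | COc1cc(C(=O)OC(C)(C)C)ccc1OC(C(=O)OCc1ccccc1)C(O)c1cc(OC)c(OCOC)c(OC)c1
F3 | step 6 | benzyl 2-[4-(tert-butoxycarbonyl)-2-methoxyphenoxy]-3-[3,5-dimethoxy-4-(methoxymethoxy)phenyl]-3-oxopropanoate (racemic) | COc1cc(C(=O)OC(C)(C)C)ccc1OC(C(=O)OCc1ccccc1)C(=O)c1cc(OC)c(OCOC)c(OC)c1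
F4 | step 6 | benzyl (2R,3S)-2-[4-(tert-butoxycarbonyl)-2-methoxyphenoxy]-3-[3,5-dimethoxy-4-(methoxymethoxy)phenyl]-3-hydroxypropanoate | COc1cc(C(=O)OC(C)(C)C)ccc1O[C@@H](C(=O)OCc1ccccc1)[C@@H](O)c1cc(OC)c(OCOC)c(OC)c1
F5 | step 9 | 4-{2-[(4R)-4-benzyl-2-oxo-1,3-oxazolidin-3-yl]-2-oxoethoxy}-3-methoxybenzoic acid | COc1cc(C(=O)O)ccc1OCC(=O)N1[C@H](Cc2ccccc2)COC1=O
F6 | step 9 | benzyl 4-{2-[(4R)-4-benzyl-2-oxo-1,3-oxazolidin-3-yl]-2-oxoethoxy}-3-methoxybenzoate | COc1cc(C(=O)OCc2ccccc2)ccc1OCC(=O)N1[C@H](Cc2ccccc2)COC1=O
F7 | step 9 | 4-(benzyloxy)-3,5-dimethoxybenzaldehyde | COc1cc(C=O)cc(OC)c1OCc1ccccc1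
F8 | step 9 | Z dibutylboron enolate of F6 (not isolated) | CCCCB(CCCC)O/C(=C\Oc1ccc(C(=O)OCc2ccccc2)cc1OC)N1[C@H](Cc2ccccc2)COC1=O
F9 | step 9 | O-dibutylboryl derivative (boron aldolate) of F10 (not isolated) | COc1cc(C(=O)OCc2ccccc2)ccc1O[C@@H](C(=O)N1[C@H](Cc2ccccc2)COC1=O)[C@@H](OB(CCCC)CCCC)c1cc(OC)c(OCc2ccccc2)c(OC)c1
F10 | step 9 | benzyl 4-{[(2R,3S)-1-[(4R)-4-benzyl-2-oxo-1,3-oxazolidin-3-yl]-3-[4-(benzyloxy)-3,5-dimethoxyphenyl]-3-hydroxy-1-oxopropan-2-yl]oxy}-3-methoxybenzoate | COc1cc(C(=O)OCc2ccccc2)ccc1O[C@@H](C(=O)N1[C@H](Cc2ccccc2)COC1=O)[C@@H](O)c1cc(OC)c(OCc2ccccc2)c(OC)c1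
F11 | step 9 | benzyl 4-{[(1S,2S)-1-[4-(benzyloxy)-3,5-dimethoxyphenyl]-1,3-dihydroxypropan-2-yl]oxy}-3-methoxybenzoate | COc1cc(C(=O)OCc2ccccc2)ccc1O[C@@H](CO)[C@@H](O)c1cc(OC)c(OCc2ccccc2)c(OC)c1
F12 | step 9 | benzyl 4-{[(2S)-1-[4-(benzyloxy)-3,5-dimethoxyphenyl]-3-hydroxy-1-oxopropan-2-yl]oxy}-3-methoxybenzoate | COc1cc(C(=O)OCc2ccccc2)ccc1O[C@@H](CO)C(=O)c1cc(OC)c(OCc2ccccc2)c(OC)c1
F13 | step 8 | tert-butyl 4-{[(1S,2S)-3-[(tert-butyldimethylsilyl)oxy]-1-[3,5-dimethoxy-4-(methoxymethoxy)phenyl]-1-hydroxypropan-2-yl]oxy}-3-methoxybenzoate | COc1cc(C(=O)OC(C)(C)C)ccc1O[C@@H](CO[Si](C)(C)C(C)(C)C)[C@@H](O)c1cc(OC)c(OCOC)c(OC)c1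
F14 | step 8 | tert-butyl 4-{[(2S)-3-[(tert-butyldimethylsilyl)oxy]-1-[3,5-dimethoxy-4-(methoxymethoxy)phenyl]-1-oxopropan-2-yl]oxy}-3-methoxybenzoate | COc1cc(C(=O)OC(C)(C)C)ccc1O[C@@H](CO[Si](C)(C)C(C)(C)C)C(=O)c1cc(OC)c(OCOC)c(OC)c1
A1 | alternative 1 | 1-[4-(benzyloxy)-3,5-dimethoxyphenyl]-2-diazoethan-1-one | COc1cc(C(=O)C=[N+]=[N-])cc(OC)c1OCc1ccccc1
A2 | alternative 1 | benzyl 4-hydroxy-3-methoxybenzoate (benzyl vanillate) | COc1cc(C(=O)OCc2ccccc2)ccc1O
A3 | alternative 1 | formaldehyde | C=O
A4 | alternative 1 | benzyl 4-{[(2S)-1-[4-(benzyloxy)-3,5-dimethoxyphenyl]-3-hydroxy-1-oxopropan-2-yl]oxy}-3-methoxybenzoate | COc1cc(C(=O)OCc2ccccc2)ccc1O[C@@H](CO)C(=O)c1cc(OC)c(OCc2ccccc2)c(OC)c1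
A5 | alternative 2 | tert-butyl 4-[(1,3-dihydroxypropan-2-yl)oxy]-3-methoxybenzoate | COc1cc(C(=O)OC(C)(C)C)ccc1OC(CO)CO
A6 | alternative 2 | vinyl acetate | CC(=O)OC=C
A7 | alternative 2 | tert-butyl 4-{[(2R)-1-acetoxy-3-hydroxypropan-2-yl]oxy}-3-methoxybenzoate | COc1cc(C(=O)OC(C)(C)C)ccc1O[C@@H](COC(C)=O)CO
A8 | alternative 3 | tert-butyl 4-{[(2S)-3-[(tert-butyldimethylsilyl)oxy]-1-oxo-1-(phenylsulfanyl)propan-2-yl]oxy}-3-methoxybenzoate | COc1cc(C(=O)OC(C)(C)C)ccc1O[C@@H](CO[Si](C)(C)C(C)(C)C)C(=O)Sc1ccccc1
A9 | alternative 3 | [3,5-dimethoxy-4-(methoxymethoxy)phenyl]boronic acid | COCOc1c(OC)cc(B(O)O)cc1OC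
A10 | alternative 3 | tert-butyl 4-{[(2S)-3-[(tert-butyldimethylsilyl)oxy]-1-[3,5-dimethoxy-4-(methoxymethoxy)phenyl]-1-oxopropan-2-yl]oxy}-3-methoxybenzoate | COc1cc(C(=O)OC(C)(C)C)ccc1O[C@@H](CO[Si](C)(C)C(C)(C)C)C(=O)c1cc(OC)c(OCOC)c(OC)c1
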